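## Retrosynthetic overview

1. Target 12 is a 2-endo-bromo-7-oxabicyclo[2.2.1]heptane (ring B: C-1 bears CH3, C-2 is CHBr, C-3 is CH2, C-4 bears ring A, C-5/C-6 are the CH2CH2 bridge; the oxolane ring is O/C-1/C-2/C-3/C-4). Ring A is a trans-4-bromo-3,3-dimethylcyclohexyl group (C-1′ CH2, C-2′ CH bonded to C-4, C-3′, C-4′, C-5′ CHBr, C-6′ CMe2). Formally 12 = 8 + Br2.
2. Disconnections, all in one step: C-2–Br and O–C-4 (the oxolane goes back to the oxirane O/C-1/C-2 of a cyclohexane, a ring smaller by two atoms); the hydrogen shift from C-4 to C-2′; C-1′–C-6′ and C-5′–Br (ring A goes back to a 1,5-diene).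
3. Enabling feature of precursor 8: the oxirane (O, C-1, C-2) lies 1,4-transannular to C-4 on the ring face that carries H-4, anti to the side chain. C-4 carries a 1,1-disubstituted alkene (C-1′=C-2′) placed 1,5 to a trisubstituted alkene (C-5′=C-6′). A cation at C-2′ can therefore only be relayed to C-4 and then be bridged by the oxirane oxygen.
4. 8 comes in three steps from (+)-cis-limonene 1,2-oxide 1 (ring B and the oxirane from the chiral pool): ozonolysis, kinetic enol triflate, Negishi coupling with the homoprenyl unit of 6.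
5. Order of ring formation: ring B with its oxirane (present in 1), then ring A, then the oxolane/oxa bridge by ring expansion of the oxirane; the last two form in step 4.

Key step: step 4

Assumption: (+)-cis-limonene 1,2-oxide (1R,2S,4R) is used as the single diastereomer; from the commercial cis/trans mixture it would be obtained by letting pyrrolidine in water consume the more reactive trans isomer.

## Route

Step 1
Reactants: 1 (+)-cis-limonene 1,2-oxide
Product: 3 1-[(1S,3R,6R)-6-methyl-7-oxabicyclo[4.1.0]heptan-3-yl]ethan-1-one, via secondary ozonide 2 (not isolated)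
Conditions: O3, CH2Cl2, −78 °C; then Me2S, −78 °C → rt
Reagents that add atoms: ozone, [O-][O+]=O
Why: Ozonolysis with reductive work-up cleaves the only C=C bond (the isopropenyl group) to the methyl ketone; the oxirane is inert to ozone and the three stereocenters of 1 are carried over unchanged.

Step 2
Reactants: 3 1-[(1S,3R,6R)-6-methyl-7-oxabicyclo[4.1.0]heptan-3-yl]ethan-1-one
Product: 5 1-[(1S,3R,6R)-6-methyl-7-oxabicyclo[4.1.0]heptan-3-yl]ethenyl trifluoromethanesulfonate, via lithium enolate 4 (not isolated)
Conditions: LiN(i-Pr)2 (1.05 equiv), THF, −78 °C; then PhNTf2, −78 → 0 °C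
Reagents that add atoms: N-phenylbis(trifluoromethanesulfonimide), FC(F)(F)S(=O)(=O)N(c1ccccc1)S(=O)(=O)C(F)(F)F
Why: Kinetic deprotonation by the hindered amide base should occur at the methyl group and not at the ring methine, and O-sulfonylation of enolate 4 (enol triflate formation) should give the terminal alkenyl triflate without touching the ring stereocenters.

Step 3
Reactants: 5 1-[(1S,3R,6R)-6-methyl-7-oxabicyclo[4.1.0]heptan-3-yl]ethenyl trifluoromethanesulfonate; 6 5-bromo-2-methylpent-2-ene
Product: 8 (1R,4R,6S)-1-methyl-4-(6-methylhepta-1,5-dien-2-yl)-7-oxabicyclo[4.1.0]heptane, via alkylzinc bromide 7 (not isolated)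
Conditions: 6, Zn dust, LiCl, THF, 50 °C; then 5, Pd(dppf)Cl2 (5 mol %), THF, 25 → 50 °C
Reagents that add atoms: none
Why: Negishi cross-coupling, in which zinc inserts into the primary C–Br bond of 6 and zerovalent palladium formed from Pd(dppf)Cl2 adds to the alkenyl C–OTf bond of 5, transmetalates with 7 and eliminates reductively to the 1,1-disubstituted alkene; these near-neutral conditions should leave the oxirane and all stereocenters untouched.

Step 4
Reactants: 8 (1R,4R,6S)-1-methyl-4-(6-methylhepta-1,5-dien-2-yl)-7-oxabicyclo[4.1.0]heptane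
Product: 12 (1R,2R,4S)-2-bromo-4-[(1S,4S)-4-bromo-3,3-dimethylcyclohexyl]-1-methyl-7-oxabicyclo[2.2.1]heptane, via exocyclic tertiary carbocation 9 (not isolated), via ring B tertiary carbocation 10 (not isolated), via tricyclic oxonium ion 11 (not isolated)
Conditions: DBDMH (0.55 equiv), chiral BINOL-derived thiophosphoramide (10 mol %), PhMe/CH2Cl2, −90 °C; then n-Bu4NBr (2 equiv), −90 → −20 °C
Reagents that add atoms: 1,3-dibromo-5,5-dimethylhydantoin, CC1(C)N(Br)C(=O)N(Br)C1=O; tetrabutylammonium bromide, CCCC[N+](CCCC)(CCCC)CCCC.[Br-]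
Why: Proposed new method: the chiral Lewis base–Br+ adduct should deliver bromonium to the Si face of C-5′ of the trisubstituted alkene (catalyst control, the catalyst enantiomer being chosen for this face), and the methylene carbon C-1′ of the 1,1-disubstituted alkene opens it at C-6′ through a chair (six-membered closure of ring A with both alkene carbons endocyclic, bromine equatorial, C-5′ S). The exocyclic cation 9 is relayed by a suprafacial 1,2-shift of H-4 into its axial lobe, which keeps ring B equatorial and trans to bromine and so sets C-2′ as S. Cation 10 is captured across a boat by the oxirane oxygen (transannular five-membered closure, possible only from the face H-4 left, which fixes C-4 as S), and bromide opens oxonium 11 by SN2 at the oxirane CH with inversion (endo C–Br, C-2 R), so that the oxirane ring O/C-1/C-2 is expanded by C-3 and C-4 to the oxolane ring. The closest known reaction types are the catalytic enantioselective bromonium-initiated polyene cyclization of homogeranyl arenes, the α-terpinyl to terpinen-4-yl hydride shift, and the transannular epoxide participation with halide opening seen when cycloocta-1,5-diene monoepoxide is brominated. The step needs 1,4- and not 1,8-type ether formation, secured by the oxirane oxygen being anti to the C-4 side chain so that it cannot reach cation 9, and it needs opening of 11 at C-2 only, secured because C-1 and C-4 are fully substituted (ionization at C-4 merely returns to 10, ionization at C-1 would leave an oxetane). Bromide must be absent while Br+ is present, which is why the bromide salt is added only after both C=C bonds have been consumed.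

## Compound list

1 | (+)-cis-limonene 1,2-oxide, (1R,4R,6S)-1-methyl-4-(prop-1-en-2-yl)-7-oxabicyclo[4.1.0]heptane (oxirane oxygen anti to the isopropenyl group) | CC(=C)[C@@H]1CC[C@@]2(C)O[C@H]2C1 | starting material
2 | secondary ozonide of 1, 3-methyl-3-[(1S,3R,6R)-6-methyl-7-oxabicyclo[4.1.0]heptan-3-yl]-1,2,4-trioxolane (epimers at the trioxolane carbon) | CC1(OCOO1)[C@@H]1CC[C@@]2(C)O[C@H]2C1 | intermediate
3 | 1-[(1S,3R,6R)-6-methyl-7-oxabicyclo[4.1.0]heptan-3-yl]ethan-1-one | CC(=O)[C@@H]1CC[C@@]2(C)O[C@H]2C1 | intermediate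
4 | lithium enolate of 3 (methyl side) | [Li]OC(=C)[C@@H]1CC[C@@]2(C)O[C@H]2C1 | intermediate
5 | 1-[(1S,3R,6R)-6-methyl-7-oxabicyclo[4.1.0]heptan-3-yl]ethenyl trifluoromethanesulfonate | C=C(OS(=O)(=O)C(F)(F)F)[C@@H]1CC[C@@]2(C)O[C@H]2C1 | intermediate
6 | 5-bromo-2-methylpent-2-ene | CC(C)=CCCBr | starting material
7 | (4-methylpent-3-en-1-yl)zinc bromide | CC(C)=CCC[Zn]Br | intermediate
8 | (1R,4R,6S)-1-methyl-4-(6-methylhepta-1,5-dien-2-yl)-7-oxabicyclo[4.1.0]heptane | CC(C)=CCCC(=C)[C@@H]1CC[C@@]2(C)O[C@H]2C1 | intermediate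
9 | (4S)-4-bromo-3,3-dimethyl-1-[(1S,3R,6R)-6-methyl-7-oxabicyclo[4.1.0]heptan-3-yl]cyclohexan-1-ylium (cation at C-2′) | CC1(C)C[C+](CC[C@@H]1Br)[C@@H]1CC[C@@]2(C)O[C@H]2C1 | intermediate
10 | (1R,6S)-4-[(1S,4S)-4-bromo-3,3-dimethylcyclohexyl]-1-methyl-7-oxabicyclo[4.1.0]heptan-4-ylium (cation at C-4 of ring B) | CC1(C)C[C@@H]([C+]2CC[C@@]3(C)O[C@H]3C2)CC[C@@H]1Br | intermediate
11 | tricyclic oxonium ion: oxirane oxygen of 10 also bonded to C-4 (O+ on C-1, C-2 and C-4), ring A as in 12 | CC1(C)C[C@@H]([C@]23CC[C@]4(C)[C@H](C2)[O+]34)CC[C@@H]1Br | intermediate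
12 | (1R,2R,4S)-2-bromo-4-[(1S,4S)-4-bromo-3,3-dimethylcyclohexyl]-1-methyl-7-oxabicyclo[2.2.1]heptane (2-endo-bromide) | CC1(C)C[C@@H]([C@@]23CC[C@@](C)(O2)[C@H](Br)C3)CC[C@@H]1Br | target

## Step count and risks

Total step count: 4. Longest linear sequence: 4 steps (1 → 3 → 5 → 8 → 12).

Steps most likely to fail:

Step 4. The cationic relay may be ended early by proton loss to the hydantoin anion, or that anion may capture oxonium 11, before bromide arrives; the C-2′ configuration may erode if the hydride shift becomes reversible; and facial control of bromonium delivery may be incomplete. The fallback replaces the one-pot ionic cascade by a radical/ionic relay. From 8 the bromocyclization is run under the same catalyst with 2,6-di-tert-butyl-4-methylpyridine, so that proton loss is deliberate and should give the olefin (1R,6S)-4-[(1S,4S)-4-bromo-3,3-dimethylcyclohexyl]-1-methyl-7-oxabicyclo[4.1.0]hept-3-ene F1 (its double-bond isomers converge on the same cations 9 and 10). Markovnikov hydrobromination by hydrogen-atom transfer (Co(acac)2, t-BuOOH, Et3SiH, TsBr) should give the tertiary bromide (1R,6S)-4-bromo-4-[(1S,4S)-4-bromo-3,3-dimethylcyclohexyl]-1-methyl-7-oxabicyclo[4.1.0]heptane F2. Its ionization in nitromethane, assisted by the oxirane oxygen and with bromide as its own nucleophile, comes back to the route at 12 through 10 and 11.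

Step 3. Zinc halide may open or rearrange the oxirane, and slow transmetalation may lead to reduction of the triflate. The fallback reverses the polarity and avoids zinc. From 5, Miyaura borylation (B2pin2, Pd(dppf)Cl2, KOPh, PhMe, 50 °C) should give 4,4,5,5-tetramethyl-2-{1-[(1S,3R,6R)-6-methyl-7-oxabicyclo[4.1.0]heptan-3-yl]ethenyl}-1,3,2-dioxaborolane F3. Suzuki–Miyaura coupling of F3 with alkyl bromide 6 (Pd(OAc)2, P(t-Bu)2Me, KOt-Bu, tert-amyl alcohol, rt) comes back to the route at 8.

Step 2. Excess amide base may eliminate triflic acid from the terminal enol triflate to give the alkyne, and proton exchange between enolate 4 and ketone 3 may erode the C-4 configuration or the site of enolization. The fallback traps the kinetic enolate on carbon and makes no triflate. From 3, enolate 4 is alkylated with 1-bromo-3-methylbut-2-ene (THF, −78 → −20 °C) to give 5-methyl-1-[(1S,3R,6R)-6-methyl-7-oxabicyclo[4.1.0]heptan-3-yl]hex-4-en-1-one F4. Wittig methylenation of F4 (Ph3P=CH2 from MePPh3Br and KOt-Bu, THF, 0 °C) comes back to the route at 8.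

Further compounds
F1 | step 4 | (1R,6S)-4-[(1S,4S)-4-bromo-3,3-dimethylcyclohexyl]-1-methyl-7-oxabicyclo[4.1.0]hept-3-ene | CC1(C)C[C@@H](C2=CC[C@@]3(C)O[C@H]3C2)CC[C@@H]1Br
F2 | step 4 | (1R,6S)-4-bromo-4-[(1S,4S)-4-bromo-3,3-dimethylcyclohexyl]-1-methyl-7-oxabicyclo[4.1.0]heptane (both C-4 epimers) | CC1(C)C[C@@H](C2(Br)CC[C@@]3(C)O[C@H]3C2)CC[C@@H]1Br
F3 | step 3 | 4,4,5,5-tetramethyl-2-{1-[(1S,3R,6R)-6-methyl-7-oxabicyclo[4.1.0]heptan-3-yl]ethenyl}-1,3,2-dioxaborolane | C=C(B1OC(C)(C)C(C)(C)O1)[C@@H]1CC[C@@]2(C)O[C@H]2C1
F4 | step 2 | 5-methyl-1-[(1S,3R,6R)-6-methyl-7-oxabicyclo[4.1.0]heptan-3-yl]hex-4-en-1-one | CC(C)=CCCC(=O)[C@@H]1CC[C@@]2(C)O[C@H]2C1
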